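The synthesis rests on disconnecting the pyran-4-one ring of the chromone at C3–C4 and O1–C8a. O1 sits on an aromatic carbon (C8a) ortho to the C4 carbonyl, so C8a can enter as an SNAr-active C–F carbon of a benzoyl chloride that already carries the C5 oxygen as a benzyl ether and the C7 methoxy group. In one operation the methyl-side enolate of a β-silyloxy methyl ketone is C-aroylated and the diketone oxygen then displaces fluoride, so the ring closes with the complete side chain attached. The ketone precursor is tert-butyl (8R)-8-silyloxy-10-oxoundecanoate, whose carbinol center comes from a Noyori hydrogenation.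

Key step: step 9

Remark: chromone numbering (O1, C2, C3, C4, C4a, C5–C8, C8a) is used, and the carbinol carbon of the side chain is called C2'.

Step 1
Reactants: 1 8-(tert-butoxy)-8-oxooctanoic acid; 2 potassium methyl malonate (potassium 3-methoxy-3-oxopropanoate)
Product: 4 10-tert-butyl 1-methyl 3-oxodecanedioate, via acyl imidazolide 3 (not isolated)
Conditions: CDI, THF, rt; then KO2CCH2CO2Me, MgCl2, Et3N, MeCN, rt to 40 °C; cold dilute HCl work-up
Reagents that add atoms: potassium methyl malonate (2), COC(=O)CC(=O)[O-].[K+]; 1,1'-carbonyldiimidazole, O=C(n1ccnc1)n1ccnc1 (imidazole present only in 3)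
Why: Masamune–Brooks homologation, in which acyl imidazolide 3 C-acylates the magnesium enolate of the malonate half-ester and the adduct loses CO2, should give the β-keto ester without touching the tert-butyl ester.

Step 2
Reactants: 4 10-tert-butyl 1-methyl 3-oxodecanedioate
Product: 5 10-tert-butyl 1-methyl (3R)-3-hydroxydecanedioate
Conditions: [RuCl(p-cymene)((R)-BINAP)]Cl (0.5 mol%), H2 (50 atm), MeOH, 50 °C
Reagents that add atoms: none
Why: Noyori asymmetric hydrogenation of a β-keto ester, in which the substrate chelates ruthenium through both carbonyls and the (R)-BINAP ligand directs hydride to the face that gives the (3R)-alcohol (the established sense for 3-oxoalkanoates with this ligand), sets the future C2' center, while the remote tert-butyl ester cannot chelate and is left alone.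

Step 3
Reactants: 5 10-tert-butyl 1-methyl (3R)-3-hydroxydecanedioate
Product: 6 10-tert-butyl 1-methyl (3R)-3-[(tert-butyldimethylsilyl)oxy]decanedioate
Conditions: TBSCl, imidazole, DMF, rt
Reagents that add atoms: tert-butyldimethylsilyl chloride, CC(C)(C)[Si](C)(C)Cl
Why: Imidazole-promoted O-silylation of the secondary alcohol is routine, does not involve the stereocenter, and blocks retro-aldol and alkoxide chemistry in the later base steps.

Step 4
Reactants: 6 10-tert-butyl 1-methyl (3R)-3-[(tert-butyldimethylsilyl)oxy]decanedioate
Product: 7 tert-butyl (8R)-8-[(tert-butyldimethylsilyl)oxy]-10-[methoxy(methyl)amino]-10-oxodecanoate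
Conditions: MeNH(OMe)·HCl (1.5 equiv), iPrMgCl (3.0 equiv), THF, −20 °C; aq NH4Cl
Reagents that add atoms: N,O-dimethylhydroxylamine hydrochloride, CNOC.Cl
Why: Weinreb amide formation by aminolysis of the methyl ester with the chloromagnesium amide should be selective, since the hindered tert-butyl ester does not react at −20 °C and the silyloxy-bearing carbon is not an acidic position.

Step 5
Reactants: 7 tert-butyl (8R)-8-[(tert-butyldimethylsilyl)oxy]-10-[methoxy(methyl)amino]-10-oxodecanoate
Product: 8 tert-butyl (8R)-8-[(tert-butyldimethylsilyl)oxy]-10-oxoundecanoate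
Conditions: MeMgBr (1.3 equiv), THF, −20 to 0 °C; aq NH4Cl
Reagents that add atoms: methylmagnesium bromide, C[Mg]Br
Why: Weinreb ketone synthesis, in which the chelated tetrahedral adduct persists until work-up so that MeMgBr adds only once, should give the methyl ketone while the tert-butyl ester is spared at or below 0 °C.

Step 6
Reactants: 9 2,6-difluoro-4-methoxybenzoic acid; 10 benzyl alcohol
Product: 13 benzyl 2-(benzyloxy)-6-fluoro-4-methoxybenzoate, via acid chloride 11 (not isolated), via benzyl ester 12 (not isolated)
Conditions: (COCl)2, cat. DMF, CH2Cl2, 0 °C to rt; evaporate; then BnOH (2.1 equiv), NaH (2.1 equiv), THF, 0 to 40 °C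
Reagents that add atoms: benzyl alcohol (10), OCc1ccccc1; oxalyl chloride, O=C(Cl)C(=O)Cl (chlorine present only in 11)
Why: After chlorination, the first equivalent of sodium benzyl oxide esterifies 11 (nucleophilic acyl substitution) and the second replaces one of the two equivalent fluorines ortho to the ester by SNAr; the benzyl ester makes any ester exchange by the alkoxide degenerate, and the first alkoxy group, which donates into the ester and replaces an inductively activating fluorine, should slow a second displacement.

Step 7
Reactants: 13 benzyl 2-(benzyloxy)-6-fluoro-4-methoxybenzoate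
Product: 14 2-(benzyloxy)-6-fluoro-4-methoxybenzoic acid
Conditions: NaOH (3 equiv), THF–H2O, 60 °C; then 1 M HCl to pH 2
Reagents that add atoms: sodium hydroxide, [Na+].[OH-]
Why: Saponification by acyl–oxygen cleavage should proceed because the small ortho fluorine leaves the ester carbonyl accessible, while the ring, carrying two alkoxy groups and then a carboxylate, is too electron-rich for hydroxide to displace the remaining fluoride (no alcohol cosolvent, so no stronger alkoxide is present).

Step 8
Reactants: 14 2-(benzyloxy)-6-fluoro-4-methoxybenzoic acid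
Product: 15 2-(benzyloxy)-6-fluoro-4-methoxybenzoyl chloride
Conditions: (COCl)2 (1.5 equiv), cat. DMF, CH2Cl2, 0 °C to rt; evaporate, use crude at once
Reagents that add atoms: oxalyl chloride, O=C(Cl)C(=O)Cl
Why: Acid chloride formation through the chloroiminium species from catalytic DMF is standard, and benzyl ether, aryl fluoride and methyl ether are inert to it.

Step 9
Reactants: 8 tert-butyl (8R)-8-[(tert-butyldimethylsilyl)oxy]-10-oxoundecanoate; 15 2-(benzyloxy)-6-fluoro-4-methoxybenzoyl chloride
Product: 18 tert-butyl (8R)-9-[5-(benzyloxy)-7-methoxy-4-oxo-4H-chromen-2-yl]-8-[(tert-butyldimethylsilyl)oxy]nonanoate, via lithium enolate 16 (not isolated), via aryl diketone 17 (not isolated)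
Conditions: LiN(SiMe3)2 (2.05 equiv), THF, −78 °C; 15 (1.05 equiv), −78 to 0 °C; AcOH; solvent exchange; K2CO3 (2 equiv), DMF, 50 °C
Reagents that add atoms: lithium bis(trimethylsilyl)amide, [Li+].C[Si](C)(C)[N-][Si](C)(C)C (lithium present only in 16)
Why: LiN(SiMe3)2 at −78 °C removes a proton from the methyl group of 8 under kinetic control, enolate 16 attacks the acyl carbon of 15 and expels chloride (bond C3–C4), and the second equivalent of base at once turns diketone 17 into its chelated enolate, which shuts off a second acylation and enolization toward C2'. After neutralization, K2CO3 in DMF re-forms that enolate, and its oxygen on the alkyl side adds to the fluorine-bearing aryl carbon ortho to the aryl ketone and expels fluoride through a Meisenheimer-type anion (bond O1–C8a). The closest known reaction type is the one-pot C-aroylation of ketone enolates with 2-halobenzoyl chlorides followed by intramolecular SNAr, as used for chromones and 4-quinolones. The pyran-4-one ring closes by a six-membered addition–elimination at a trigonal carbon (6-exo-trig counted on the C8–C8a π bond); no stereocenter is formed, and C2' keeps its configuration because its hydrogen is not acidic and the neighboring methylene is never enolized. The step needs methyl-side enolization (kinetic amide base, low temperature), C- over O-acylation (lithium counter-ion in THF, and an enol ester would itself pass its acyl group to remaining enolate), the ketone and not the tert-butyl ester as carbon acid (several pKa units apart, base limited to 2.05 equiv) and loss of fluoride and not benzyl oxide (fluorine makes its carbon the more electrophilic site and is the better leaving group when addition is rate-limiting). Both alkoxy groups stand meta to the C–F carbon, so they do not oppose the anionic intermediate by resonance and only weaken the activating ortho carbonyl, which the intramolecular delivery of the nucleophile offsets.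

Step 10
Reactants: 18 tert-butyl (8R)-9-[5-(benzyloxy)-7-methoxy-4-oxo-4H-chromen-2-yl]-8-[(tert-butyldimethylsilyl)oxy]nonanoate
Product: 19 tert-butyl (8R)-8-[(tert-butyldimethylsilyl)oxy]-9-(5-hydroxy-7-methoxy-4-oxo-4H-chromen-2-yl)nonanoate
Conditions: H2 (1 atm), 10% Pd/C, EtOAc, rt
Reagents that add atoms: none
Why: Hydrogenolysis of the aryl benzyl ether at 1 atm in ethyl acetate should be much faster than saturation of the C2–C3 double bond of the pyranone, and silyl ether and tert-butyl ester are stable under these neutral conditions.

Step 11
Reactants: 19 tert-butyl (8R)-8-[(tert-butyldimethylsilyl)oxy]-9-(5-hydroxy-7-methoxy-4-oxo-4H-chromen-2-yl)nonanoate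
Product: 20 (8R)-8-hydroxy-9-(5-hydroxy-7-methoxy-4-oxo-4H-chromen-2-yl)nonanoic acid (penithochromone S)
Conditions: TFA–H2O (9:1), 0 °C to rt; evaporate; aq NaHCO3–THF, then pH 3
Reagents that add atoms: none
Why: Acidolysis should cleave the tert-butyl ester by alkyl–oxygen fission (the cation leaves as isobutene) and hydrolyze the secondary silyl ether, while chromone, aryl methyl ether and the C2' configuration (no ionization at an unactivated secondary carbinol) are unaffected; the brief bicarbonate treatment hydrolyzes any trifluoroacetate of the C2' alcohol.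

Compound list
1 | 8-(tert-butoxy)-8-oxooctanoic acid | CC(C)(C)OC(=O)CCCCCCC(=O)O | starting material
2 | potassium methyl malonate (potassium 3-methoxy-3-oxopropanoate) | COC(=O)CC(=O)[O-].[K+] | starting material
3 | tert-butyl 8-(1H-imidazol-1-yl)-8-oxooctanoate | CC(C)(C)OC(=O)CCCCCCC(=O)n1ccnc1 | intermediate
4 | 10-tert-butyl 1-methyl 3-oxodecanedioate | COC(=O)CC(=O)CCCCCCC(=O)OC(C)(C)C | intermediate
5 | 10-tert-butyl 1-methyl (3R)-3-hydroxydecanedioate | COC(=O)C[C@H](O)CCCCCCC(=O)OC(C)(C)C | intermediate
6 | 10-tert-butyl 1-methyl (3R)-3-[(tert-butyldimethylsilyl)oxy]decanedioate | COC(=O)C[C@H](O[Si](C)(C)C(C)(C)C)CCCCCCC(=O)OC(C)(C)C | intermediate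
7 | tert-butyl (8R)-8-[(tert-butyldimethylsilyl)oxy]-10-[methoxy(methyl)amino]-10-oxodecanoate | CON(C)C(=O)C[C@H](O[Si](C)(C)C(C)(C)C)CCCCCCC(=O)OC(C)(C)C | intermediate
8 | tert-butyl (8R)-8-[(tert-butyldimethylsilyl)oxy]-10-oxoundecanoate | CC(=O)C[C@H](O[Si](C)(C)C(C)(C)C)CCCCCCC(=O)OC(C)(C)C | intermediate
9 | 2,6-difluoro-4-methoxybenzoic acid | COc1cc(F)c(C(=O)O)c(F)c1 | starting material
10 | benzyl alcohol | OCc1ccccc1 | starting material
11 | 2,6-difluoro-4-methoxybenzoyl chloride | COc1cc(F)c(C(=O)Cl)c(F)c1 | intermediate
12 | benzyl 2,6-difluoro-4-methoxybenzoate | COc1cc(F)c(C(=O)OCc2ccccc2)c(F)c1 | intermediate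
13 | benzyl 2-(benzyloxy)-6-fluoro-4-methoxybenzoate | COc1cc(F)c(C(=O)OCc2ccccc2)c(OCc2ccccc2)c1 | intermediate
14 | 2-(benzyloxy)-6-fluoro-4-methoxybenzoic acid | COc1cc(F)c(C(=O)O)c(OCc2ccccc2)c1 | intermediate
15 | 2-(benzyloxy)-6-fluoro-4-methoxybenzoyl chloride | COc1cc(F)c(C(=O)Cl)c(OCc2ccccc2)c1 | intermediate
16 | lithium (4R)-11-(tert-butoxy)-4-[(tert-butyldimethylsilyl)oxy]-11-oxoundec-1-en-2-olate (methyl-side lithium enolate of 8) | [Li+].[O-]C(=C)C[C@H](O[Si](C)(C)C(C)(C)C)CCCCCCC(=O)OC(C)(C)C | intermediate
17 | tert-butyl (8R)-12-[2-(benzyloxy)-6-fluoro-4-methoxyphenyl]-8-[(tert-butyldimethylsilyl)oxy]-10,12-dioxododecanoate | COc1cc(F)c(C(=O)CC(=O)C[C@H](O[Si](C)(C)C(C)(C)C)CCCCCCC(=O)OC(C)(C)C)c(OCc2ccccc2)c1 | intermediate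
18 | tert-butyl (8R)-9-[5-(benzyloxy)-7-methoxy-4-oxo-4H-chromen-2-yl]-8-[(tert-butyldimethylsilyl)oxy]nonanoate | COc1cc(OCc3ccccc3)c2c(=O)cc(C[C@H](O[Si](C)(C)C(C)(C)C)CCCCCCC(=O)OC(C)(C)C)oc2c1 | intermediate
19 | tert-butyl (8R)-8-[(tert-butyldimethylsilyl)oxy]-9-(5-hydroxy-7-methoxy-4-oxo-4H-chromen-2-yl)nonanoate | COc1cc(O)c2c(=O)cc(C[C@H](O[Si](C)(C)C(C)(C)C)CCCCCCC(=O)OC(C)(C)C)oc2c1 | intermediate
20 | (8R)-8-hydroxy-9-(5-hydroxy-7-methoxy-4-oxo-4H-chromen-2-yl)nonanoic acid (penithochromone S) | COc1cc(O)c2c(=O)cc(C[C@H](O)CCCCCCC(=O)O)oc2c1 | target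

Total step count: 11. Longest linear sequence: 8 steps (steps 1–5, 9, 10 and 11, from 1).

Steps most likely to fail

Step 9. The enolate may be acylated at oxygen or twice, surplus amide base may enolize the tert-butyl ester, fluoride displacement on the electron-rich ring may be slow, and prolonged base may expel the silyloxy group once the C2 methylene of the chromone has become acidic. The fallback reverses the polarity of the C–C bond formation and sets out from 15 and 6. Acid chloride 15 is converted with Me2CuLi (THF, −78 °C) into 1-[2-(benzyloxy)-6-fluoro-4-methoxyphenyl]ethan-1-one F1. Its lithium enolate (LiN(SiMe3)2, with F1 in slight excess so that no free amide remains) undergoes a crossed Claisen condensation with methyl ester 6 (THF, −78 °C to rt) to give diketone 17. This is closed with K2CO3 in DMF as in the second stage of step 9, and the route is rejoined at 18. This forms C2–C3 instead of C3–C4, needs no regioselective enolization of an aliphatic ketone, and leaves out steps 4 and 5.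

Step 11. Strong acid may promote loss of water from C2' into conjugation with the pyranone, the liberated tert-butyl cation may alkylate ring A, or the C2' hydroxyl may stay trifluoroacetylated. The fallback uses two separate mild operations and sets out from 19. HF·pyridine (THF–pyridine, 0 °C to rt) removes the silyl group to give tert-butyl (8R)-8-hydroxy-9-(5-hydroxy-7-methoxy-4-oxo-4H-chromen-2-yl)nonanoate F2. ZnBr2 in CH2Cl2 at rt then cleaves the tert-butyl ester under aprotic Lewis-acid conditions, and the route is rejoined at 20.

Step 6. The alkoxide may be consumed unevenly between acylation and fluoride displacement, giving incomplete or double substitution, or it may attack the benzylic carbon of the ester. The fallback introduces the oxygen with hydroxide on the free acid and the benzyl groups afterwards, and sets out from 9. Heating 9 with NaOH in DMSO (130 °C), where the carboxylate directs displacement of one ortho fluorine and the resulting dianion resists a second one, gives 2-fluoro-6-hydroxy-4-methoxybenzoic acid F3. O-Alkylation of both acidic groups with benzyl bromide and K2CO3 in DMF gives 13, where the route is rejoined.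

Further compounds
F1 | step 9 | 1-[2-(benzyloxy)-6-fluoro-4-methoxyphenyl]ethan-1-one | COc1cc(F)c(C(C)=O)c(OCc2ccccc2)c1
F2 | step 11 | tert-butyl (8R)-8-hydroxy-9-(5-hydroxy-7-methoxy-4-oxo-4H-chromen-2-yl)nonanoate | COc1cc(O)c2c(=O)cc(C[C@H](O)CCCCCCC(=O)OC(C)(C)C)oc2c1
F3 | step 6 | 2-fluoro-6-hydroxy-4-methoxybenzoic acid | COc1cc(O)c(C(=O)O)c(F)c1
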